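**Plan**

1. Cyclohexene numbering: C1 (sp2, methyl), C2 (sp2, H), C3 (bears ring A, the acyl ring of the chalcone arm), C4 (bears the aroyl group, ring E), C5 (bears ring G, 2,4-dihydroxyphenyl), C6 (CH2). Ring B is the far ring of the chalcone arm.
2. Cuts, in retrosynthetic order: eight O–MOM bonds, then Cα=Cβ of the chalcone arm (aldol). Next C5–C6, re-joined as C5–C2 (retro 1,3-shift, six- to four-membered ring), then C2–isopropenyl (back to a C2 carboxyl group). Next C2–C3, re-opened by insertion of NH (four- to five-membered ring), and last C2–C5 and C3–C4 (retro 1,3-dipolar cycloaddition to a chalcone and a glycine imine).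
3. Enabling feature: the C5–C6 bond is benzylic to the acyl-free, doubly oxygenated ring G and allylic to C1=C2. The ring C1–C6 is therefore the 1,3-shift isomer of the 1-aryl-2-isopropenylcyclobutane C2–C3–C4–C5, whose C2–C5 bond opens on one-electron oxidation of ring G.
4. Forward order of rings: pyrrolidine (N, C2, C5, C4, C3) by cycloaddition, cyclobutane (C2–C5) by loss of nitrogen, cyclohexene (C1–C6) by ring expansion. The chalcone arm is then joined and the phenols are freed.
5. Stereochemistry: C3, C4 and C5 are all set in one silver-catalysed endo cycloaddition (chiral ferrocenyl ligand gives the absolute sense, endo mode gives 3,4-cis, E enone gives 4,5-trans). They are carried through a stereoretentive contraction and a suprafacial, retentive expansion. Alkene geometries come from a syn hydroboration and two Claisen–Schmidt condensations.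

Key step: step 15

Assumption: the facial sense of the silver/ThioClickFerrophos cycloaddition is ligand-controlled for this hindered imine too, and the ligand antipode that leads to the (2R,3S,4R,5S)-pyrrolidine is the one used. (MOM = methoxymethyl, rt = room temperature.)

**Step 1**
Reactants: 1 2,4-dihydroxyacetophenone
Product: 2 1-(2,4-dihydroxy-3-iodophenyl)ethanone
Conditions: I2, HIO3, EtOH–H2O, 40 °C
Reagents that add atoms: iodine, [I][I]; iodic acid, OI(=O)=O
Why: Electrophilic aromatic iodination goes to C3, the position activated by both hydroxyl groups, as is known for this ketone with iodine/iodic acid.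

**Step 2**
Reactants: 2 1-(2,4-dihydroxy-3-iodophenyl)ethanone
Product: 3 1-[3-iodo-2,4-bis(methoxymethoxy)phenyl]ethanone
Conditions: NaH, MOMCl, DMF, 0 °C to rt
Reagents that add atoms: chloromethyl methyl ether, COCCl
Why: Williamson-type O-alkylation of both phenoxides, in which NaH also frees the hydrogen-bonded 2-OH.

**Step 3**
Reactants: 4 3-methylbut-1-yne; 5 pinacolborane
Product: 6 (E)-2-(3-methylbut-1-enyl)-4,4,5,5-tetramethyl-1,3,2-dioxaborolane
Conditions: Cp2ZrHCl (5 mol%), Et3N (5 mol%), neat, 60 °C
Reagents that add atoms: none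
Why: Zirconium-hydride-catalysed syn hydroboration of the terminal alkyne places boron at the terminus and fixes the E geometry.

**Step 4**
Reactants: 3 1-[3-iodo-2,4-bis(methoxymethoxy)phenyl]ethanone; 6 (E)-alkenyl boronate
Product: 7 1-{2,4-bis(methoxymethoxy)-3-[(E)-3-methylbut-1-enyl]phenyl}ethanone (ring E ketone)
Conditions: Pd(dppf)Cl2 (5 mol%), K2CO3, dioxane–H2O, 80 °C
Reagents that add atoms: none
Why: Suzuki–Miyaura coupling keeps the alkenyl geometry, and alkenyl boronates are known to couple at this doubly ortho-alkoxylated iodide position.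

**Step 5**
Reactants: 8 2,4-dihydroxybenzaldehyde
Product: 9 2,4-bis(methoxymethoxy)benzaldehyde
Conditions: NaH, MOMCl, DMF, 0 °C to rt
Reagents that add atoms: chloromethyl methyl ether, COCCl
Why: Williamson-type O-alkylation of both phenoxides.

**Step 6**
Reactants: 7 ring E ketone; 9 2,4-bis(methoxymethoxy)benzaldehyde
Product: 10 (E)-1-{2,4-bis(methoxymethoxy)-3-[(E)-3-methylbut-1-enyl]phenyl}-3-[2,4-bis(methoxymethoxy)phenyl]prop-2-en-1-one
Conditions: KOH, EtOH, rt
Reagents that add atoms: none
Why: Claisen–Schmidt condensation, in which E1cB loss of water gives the E enone and MOM ethers are inert to base.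

**Step 7**
Reactants: 3 1-[3-iodo-2,4-bis(methoxymethoxy)phenyl]ethanone; 11 vinylboronic acid pinacol ester
Product: 12 1-[2,4-bis(methoxymethoxy)-3-vinylphenyl]ethanone
Conditions: Pd(dppf)Cl2 (5 mol%), K2CO3, dioxane–H2O, 80 °C
Reagents that add atoms: none
Why: Suzuki–Miyaura vinylation of the same iodide, and the inner vinyl carbon becomes C3 of the target ring.

**Step 8**
Reactants: 12 1-[2,4-bis(methoxymethoxy)-3-vinylphenyl]ethanone
Product: 13 3-acetyl-2,6-bis(methoxymethoxy)benzaldehyde
Conditions: OsO4 (2 mol%), NaIO4, 2,6-lutidine, dioxane–H2O, rt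
Reagents that add atoms: sodium periodate, [Na+].[O-]I(=O)(=O)=O
Why: Lemieux–Johnson cleavage of the only alkene present spares the electron-rich arene and the ketone.

**Step 9**
Reactants: 13 3-acetyl-2,6-bis(methoxymethoxy)benzaldehyde; 14 glycine allyl ester 4-toluenesulfonate
Product: 15 allyl (E)-N-[3-acetyl-2,6-bis(methoxymethoxy)benzylidene]glycinate
Conditions: Et3N, MgSO4, CH2Cl2, rt
Reagents that add atoms: none
Why: Imine condensation takes place at the aldehyde, which is far more electrophilic than the hindered aryl methyl ketone, and gives the E aldimine.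

**Step 10**
Reactants: 15 glycine imine; 10 chalcone
Product: 16 allyl (2R,3S,4R,5S)-5-[3-acetyl-2,6-bis(methoxymethoxy)phenyl]-3-[2,4-bis(methoxymethoxy)phenyl]-4-{2,4-bis(methoxymethoxy)-3-[(E)-3-methylbut-1-enyl]benzoyl}pyrrolidine-2-carboxylate (ester, ring A and aroyl all cis, ring G trans)
Conditions: AgOAc (5 mol%), ThioClickFerrophos (antipode as assumed, 5.5 mol%), Et2O–THF, −25 °C
Reagents that add atoms: none
Why: Catalytic asymmetric 1,3-dipolar cycloaddition of the N,O-chelated W-shaped silver azomethine ylide, in which the ylide carbon (C2) adds to the enone β-carbon (C5) and the imine carbon (C3) closes on C4, so that the ylide shape gives ester/ring A cis, the endo mode gives 3,4-cis, the E enone gives 4,5-trans and the ligand selects the face.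

**Step 11**
Reactants: 16 pyrrolidine
Product: 18 allyl cyclobutanecarboxylate with the C2 ester, C3 ring A and C4 aroyl group all cis and C5 ring G trans, via isodiazene 17 (not isolated)
Conditions: N-(benzyloxy)-N-(pivaloyloxy)-4-(trifluoromethyl)benzamide (1.5 equiv), THF, 45 °C
Reagents that add atoms: N-(benzyloxy)-N-(pivaloyloxy)-4-(trifluoromethyl)benzamide, CC(C)(C)C(=O)ON(OCc1ccccc1)C(=O)c1ccc(C(F)(F)F)cc1 (its nitrogen enters 17 and leaves again as N2; nothing of it stays in 18)
Why: Nitrogen deletion (pyrrolidine-to-cyclobutane contraction), in which the amine displaces pivalate at the anomeric amide nitrogen, the isodiazene expels N2, and the singlet 1,4-diradical (C2 ester-stabilised, C3 benzylic) collapses faster than it rotates, so the C2–C3 bond forms with retention at both carbons.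

**Step 12**
Reactants: 18 cyclobutane allyl ester
Product: 19 the corresponding cyclobutanecarboxylic acid (same configuration)
Conditions: Pd(PPh3)4 (5 mol%), morpholine, THF, rt; pH 4 buffer work-up
Reagents that add atoms: none
Why: Tsuji–Trost-type deallylation with zerovalent palladium is neutral enough to spare the MOM ethers, both ketones and the epimerisable C4 centre.

**Step 13**
Reactants: 19 cyclobutanecarboxylic acid
Product: 20 its N-(tetrachlorophthalimidyl) ester
Conditions: N-hydroxytetrachlorophthalimide, N,N'-diisopropylcarbodiimide, DMAP (10 mol%), CH2Cl2, rt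
Reagents that add atoms: N-hydroxytetrachlorophthalimide, ON1C(=O)c2c(Cl)c(Cl)c(Cl)c(Cl)c2C1=O
Why: Steglich-type carbodiimide esterification gives the redox-active ester without touching any stereocentre.

**Step 14**
Reactants: 20 redox-active ester
Product: 21 isopropenylcyclobutane (C2 isopropenyl cis to ring G on C5 and trans to ring A on C3, ring A and aroyl cis, aroyl and ring G trans)
Conditions: isopropenylmagnesium bromide, ZnCl2, THF, 0 °C; then 20, Ni(acac)2 (10 mol%), 2,2'-bipyridine (10 mol%), THF–DMF, rt
Reagents that add atoms: isopropenylmagnesium bromide, C=C(C)[Mg]Br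
Why: Nickel-catalysed decarboxylative alkenylation of a redox-active ester with an alkenylzinc reagent, in which the secondary C2 radical is captured on the face opposite ring A and the aroyl group (this centre is erased in step 15) and the ketones are inert to the organozinc.

**Step 15**
Reactants: 21 isopropenylcyclobutane
Product: 22 1-{3-[(1S,5S,6R)-series cyclohexenyl]…}ethanone, that is the (3S,4R,5S)-cyclohexene with methyl on C1, 3-acetyl-2,6-bis(methoxymethoxy)phenyl on C3, the MOM-protected aroyl group on C4 and 2,4-bis(methoxymethoxy)phenyl on C5 (3,4-cis, 4,5-trans)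
Conditions: (4-BrC6H4)3N SbCl6 (10 mol%), 2,6-di-tert-butylpyridine (30 mol%), CH2Cl2, −20 to 0 °C
Reagents that add atoms: none
Why: One-electron oxidation of ring G, the only arene of 21 with two alkoxy groups and no acyl group, weakens the C2–C5 bond, which is benzylic to the hole and allylic to the isopropenyl group, so that C5 slides suprafacially from C2 to the methylene terminus C6 and the product radical cation passes the hole to the next molecule of 21 (chain). The closest known reaction type is the aminium-salt (hole) catalysed vinylcyclobutane-to-cyclohexene rearrangement of 1-(alkoxyaryl)-2-vinylcyclobutanes, which runs at or below 0 °C with retention at the migrating carbon. The six-membered ring closes by C5–C6 bonding at the far end of the C2–C1–C6 allyl unit (6-endo with respect to the C1=C6 bond), while return to C2 (4-exo) only regenerates 21, and release of the strain of the tetrasubstituted four-membered ring makes the expansion irreversible. C3 and C4 are spectators, C5 keeps its configuration because the short C3–C4 tether holds the same face of C5 toward the allyl unit and ring G, cis to the isopropenyl group, points away from it, and C2 becomes sp2, so the 3,4-cis-4,5-trans pattern of 16 is delivered unchanged. The step needs C2–C5 cleavage in preference to C4–C5 or C2–C3 cleavage and to cycloreversion, which is secured by allyl stabilisation at C2, by the higher oxidation potentials of the acyl-bearing rings A and E and by the low temperature, while the hindered pyridine keeps adventitious acid from the isopropenyl group and the MOM ethers. The position of the new double bond (C1=C2, methyl on C1) follows from the allyl transposition and needs no further control.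

**Step 16**
Reactants: 22 cyclohexene methyl ketone; 9 2,4-bis(methoxymethoxy)benzaldehyde
Product: 23 octakis-O-MOM artonin C
Conditions: KOH, EtOH, 0 °C to rt
Reagents that add atoms: none
Why: Claisen–Schmidt condensation at the only methyl ketone gives the E enone, and the other enolisable site, the C4 methine, is flanked by two aryl-bearing carbons and already holds the favoured arrangement (aroyl and ring G diequatorial, ring A pseudoaxial).

**Step 17**
Reactants: 23 octakis-O-MOM artonin C
Product: 24 artonin C
Conditions: TMSOTf, 2,2'-bipyridyl, MeCN, 0 °C to rt; then H2O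
Reagents that add atoms: none
Why: Silyl triflate/bipyridyl cleavage of aromatic MOM ethers runs through aryl silyl ethers under non-acidic conditions, which avoids acid-induced ketalisation of the C4 ketone with the neighbouring phenols and cyclisation onto the alkenes, and touches no stereocentre.

**Compound list**

1 | 2,4-dihydroxyacetophenone | CC(=O)c1ccc(O)cc1O | starting material
2 | 1-(2,4-dihydroxy-3-iodophenyl)ethanone | CC(=O)c1ccc(O)c(I)c1O | intermediate
3 | 1-[3-iodo-2,4-bis(methoxymethoxy)phenyl]ethanone | CC(=O)c1ccc(OCOC)c(I)c1OCOC | intermediate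
4 | 3-methylbut-1-yne | CC(C)C#C | starting material
5 | pinacolborane | [H]B1OC(C)(C)C(C)(C)O1 | starting material
6 | (E)-2-(3-methylbut-1-enyl)-4,4,5,5-tetramethyl-1,3,2-dioxaborolane | CC(C)/C=C/B1OC(C)(C)C(C)(C)O1 | intermediate
7 | 1-{2,4-bis(methoxymethoxy)-3-[(E)-3-methylbut-1-enyl]phenyl}ethanone | CC(=O)c1ccc(OCOC)c(/C=C/C(C)C)c1OCOC | intermediate
8 | 2,4-dihydroxybenzaldehyde | O=Cc1ccc(O)cc1O | starting material
9 | 2,4-bis(methoxymethoxy)benzaldehyde | O=Cc1ccc(OCOC)cc1OCOC | intermediate
10 | MOM-protected E chalcone (rings E and G) | O=C(/C=C/c1ccc(OCOC)cc1OCOC)c1ccc(OCOC)c(/C=C/C(C)C)c1OCOC | intermediate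
11 | vinylboronic acid pinacol ester | C=CB1OC(C)(C)C(C)(C)O1 | starting material
12 | 1-[2,4-bis(methoxymethoxy)-3-vinylphenyl]ethanone | CC(=O)c1ccc(OCOC)c(C=C)c1OCOC | intermediate
13 | 3-acetyl-2,6-bis(methoxymethoxy)benzaldehyde | CC(=O)c1ccc(OCOC)c(C=O)c1OCOC | intermediate
14 | glycine allyl ester 4-toluenesulfonate | NCC(=O)OCC=C.Cc1ccc(S(=O)(=O)O)cc1 | starting material
15 | allyl (E)-N-[3-acetyl-2,6-bis(methoxymethoxy)benzylidene]glycinate | C=CCOC(=O)C/N=C/c1c(OCOC)ccc(C(C)=O)c1OCOC | intermediate
16 | (2R,3S,4R,5S)-pyrrolidine endo adduct | C=CCOC(=O)[C@@H]1N[C@H](c2c(OCOC)ccc(C(C)=O)c2OCOC)[C@H](C(=O)c2ccc(OCOC)c(/C=C/C(C)C)c2OCOC)[C@H]1c2ccc(OCOC)cc2OCOC | intermediate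
17 | isodiazene (1,1-diazene) of 16 | C=CCOC(=O)[C@@H]1[N+](=[N-])[C@H](c2c(OCOC)ccc(C(C)=O)c2OCOC)[C@H](C(=O)c2ccc(OCOC)c(/C=C/C(C)C)c2OCOC)[C@H]1c2ccc(OCOC)cc2OCOC | intermediate
18 | cyclobutane allyl ester (ester, ring A, aroyl cis; ring G trans) | C=CCOC(=O)[C@@H]1[C@H](c2c(OCOC)ccc(C(C)=O)c2OCOC)[C@H](C(=O)c2ccc(OCOC)c(/C=C/C(C)C)c2OCOC)[C@H]1c2ccc(OCOC)cc2OCOC | intermediate
19 | cyclobutanecarboxylic acid | OC(=O)[C@@H]1[C@H](c2c(OCOC)ccc(C(C)=O)c2OCOC)[C@H](C(=O)c2ccc(OCOC)c(/C=C/C(C)C)c2OCOC)[C@H]1c2ccc(OCOC)cc2OCOC | intermediate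
20 | N-(tetrachlorophthalimidyl) ester of 19 | O=C(ON2C(=O)c3c(Cl)c(Cl)c(Cl)c(Cl)c3C2=O)[C@@H]1[C@H](c2c(OCOC)ccc(C(C)=O)c2OCOC)[C@H](C(=O)c2ccc(OCOC)c(/C=C/C(C)C)c2OCOC)[C@H]1c2ccc(OCOC)cc2OCOC | intermediate
21 | isopropenylcyclobutane (isopropenyl cis to ring G) | C=C(C)[C@H]1[C@H](c2c(OCOC)ccc(C(C)=O)c2OCOC)[C@H](C(=O)c2ccc(OCOC)c(/C=C/C(C)C)c2OCOC)[C@H]1c2ccc(OCOC)cc2OCOC | intermediate
22 | (3S,4R,5S)-cyclohexene methyl ketone | CC1=C[C@H](c2c(OCOC)ccc(C(C)=O)c2OCOC)[C@H](C(=O)c2ccc(OCOC)c(/C=C/C(C)C)c2OCOC)[C@@H](c2ccc(OCOC)cc2OCOC)C1 | intermediate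
23 | octakis-O-MOM artonin C | CC1=C[C@H](c2c(OCOC)ccc(C(=O)/C=C/c3ccc(OCOC)cc3OCOC)c2OCOC)[C@H](C(=O)c2ccc(OCOC)c(/C=C/C(C)C)c2OCOC)[C@@H](c2ccc(OCOC)cc2OCOC)C1 | intermediate
24 | artonin C | CC1=C[C@H](c2c(O)ccc(C(=O)/C=C/c3ccc(O)cc3O)c2O)[C@H](C(=O)c2ccc(O)c(/C=C/C(C)C)c2O)[C@@H](c2ccc(O)cc2O)C1 | target

**Step count and risks**

Total step count: 17. Longest linear sequence: 13 steps (steps 1, 2, 7, 8, 9, 10, 11, 12, 13, 14, 15, 16, 17).

Steps most likely to fail:

Step 15. Three processes threaten this step.
- The opened radical cation may fall apart by cycloreversion and re-add without memory of configuration.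
- The hole may settle on the alkenyl side chain of ring E.
- Traces of acid may strip MOM groups or protonate the isopropenyl group.

The fallback sets out from 18 and comes back at 22. It keeps the four-to-six ring growth but replaces the sigmatropic shift by a polar two-atom insertion.
- Compound 18 is itself a vicinal donor–acceptor cyclobutane, with the ester on C2 and ring G on C5.
- With Sc(OTf)3 and 2-(trimethylsilyloxy)propene in CH2Cl2 at −20 °C it should undergo the known formal [4+2] annulation of donor–acceptor cyclobutanes with silyl enol ethers.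
- In that annulation the enol ether methylene (future C6) attacks C5 anti to the aroyl group. The ester enolate at C2 then closes on the oxocarbenium carbon (future C1) and gives the silyloxy cyclohexane ester F1.
- Deallylation as in step 12, with loss of the silyl group on work-up, gives the β-hydroxy acid F2.
- Decarboxylative dehydration of F2 with N,N-dimethylformamide dineopentyl acetal in warm toluene places the double bond between C1 and C2 and gives 22.

Step 11. N–N bond formation at the doubly α-branched nitrogen may be sluggish. The 1,4-diradical may fragment into two alkenes instead of closing, or may lose its stereochemical memory.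

The fallback sets out from 16 and comes back at 17, and so at 18. It separates amination from oxidation, so a small electrophile meets the hindered nitrogen and N2 is lost at low temperature.
- tert-Butyl nitrite gives the N-nitrosopyrrolidine F3.
- Zinc in acetic acid reduces F3 to the N-aminopyrrolidine F4.
- PhI(OAc)2 in CH2Cl2 at −20 °C oxidises F4 to 17, which collapses to 18.

Step 10. With two ortho substituents on the imine aryl group and an electron-rich enone, the reaction may stall after the Michael addition without Mannich closure. It may also show poor endo/exo or facial selectivity.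

The fallback sets out from 15 and 10 and comes back at 16. It gives up asymmetric catalysis for resolution.
- The lithium ylide (LiBr, Et3N, THF, rt) is used for a racemic, endo-selective stepwise cycloaddition under more forcing conditions.
- Compound 16 is then separated from the mirror-image pyrrolidine F5 by preparative chromatography on a chiral stationary phase.

**Further compounds**

F1 | step 15 | allyl 2-methyl-2-(trimethylsilyloxy)cyclohexanecarboxylate bearing ring A, the aroyl group and ring G as in 22 (C1 and C2 configuration open) | C=CCOC(=O)C1[C@H](c2c(OCOC)ccc(C(C)=O)c2OCOC)[C@H](C(=O)c2ccc(OCOC)c(/C=C/C(C)C)c2OCOC)[C@@H](c2ccc(OCOC)cc2OCOC)CC1(C)O[Si](C)(C)C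
F2 | step 15 | corresponding 2-hydroxy-2-methylcyclohexanecarboxylic acid | OC(=O)C1[C@H](c2c(OCOC)ccc(C(C)=O)c2OCOC)[C@H](C(=O)c2ccc(OCOC)c(/C=C/C(C)C)c2OCOC)[C@@H](c2ccc(OCOC)cc2OCOC)CC1(C)O
F3 | step 11 | N-nitroso derivative of 16 | C=CCOC(=O)[C@@H]1N(N=O)[C@H](c2c(OCOC)ccc(C(C)=O)c2OCOC)[C@H](C(=O)c2ccc(OCOC)c(/C=C/C(C)C)c2OCOC)[C@H]1c2ccc(OCOC)cc2OCOC
F4 | step 11 | N-amino derivative of 16 | C=CCOC(=O)[C@@H]1N(N)[C@H](c2c(OCOC)ccc(C(C)=O)c2OCOC)[C@H](C(=O)c2ccc(OCOC)c(/C=C/C(C)C)c2OCOC)[C@H]1c2ccc(OCOC)cc2OCOC
F5 | step 10 | (2S,3R,4S,5R)-pyrrolidine, mirror image of 16 | C=CCOC(=O)[C@H]1N[C@@H](c2c(OCOC)ccc(C(C)=O)c2OCOC)[C@@H](C(=O)c2ccc(OCOC)c(/C=C/C(C)C)c2OCOC)[C@@H]1c2ccc(OCOC)cc2OCOC
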